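**Remarks on the chemistry (assumptions)**
- Carotenoid numbering is used for positions: ring C1 (gem-dimethyl carbon) to C6 (ring carbon bearing C7), C3 the carbinol, chain C7 to C8'. The target is (3S,6R), with the C3 hydroxyl and C7 on the same ring face.
- The facial sense of the epoxidation in step 3 is assigned by analogy with 1,2-dihydronaphthalene, where the (R,R) ligand gives the (1R,2S)-oxide. This maps onto the (3S,4R)-epoxide needed here.
- All-E crocetin dialdehyde is taken as a purchasable C20 building block.

## Analysis of the target

The target is a C30 apocarotenal. An ε-type end group (2,6,6-trimethylcyclohex-2-ene ring, C1–C6) carries a hydroxyl at C3 and, at C6, an all-E octaene chain from C7 to C9' that ends in the α-methyl enal C8'. It has two stereocentres, C3 (S) and C6 (R), placed 1,4 across the ring alkene C4=C5, with the hydroxyl and C7 cis. The section C8 to C8' is the carbon skeleton of a symmetrical C20 dialdehyde, so the chain is unsymmetrical only through its two ends. The polyene is sensitive to light, oxygen and acid, and the allylic C3 carbinol ionises easily. The C6–H is doubly allylic and, through the polyene, a vinylogous α-hydrogen of the aldehyde, so base can epimerise C6 or pull the ring alkene into conjugation. The difficulty lies in the ring: the cis-1,4 pair must be set absolutely, C6 sits beside the quaternary C1, and the C4=C5 alkene must be placed out of conjugation and kept there. The strategy reads the C3 oxygen, the C4=C5 alkene and the C6–H as the result of an allylic hydrogenolysis with 1,3-shift. A 3,4-epoxide beside a C5=C6 alkene, ionised at C4 and reduced at C6 on the face away from the oxygen, gives this pattern, and safranal 1 already holds all ten carbons of that ring fragment.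

## Retrosynthetic reasoning

**C7=C8.** Target 13 comes from its silyl ether 12, and 12 is cut at C7=C8 into the ring sulfone 9 and crocetin dialdehyde 10. This cut keeps the whole C20 polyene, with seven E double bonds, as a bought unit. Only one disubstituted alkene is made, and the ring fragment stays small. The forward olefination must react at one aldehyde of a symmetrical dialdehyde, give the E alkene, and keep excess base away from the C6–H of the product.

**C7–S and the protecting groups.** Sulfone 9 comes from sulfide 8 and that from alcohol 7 by substitution at C7. This needs the C7 hydroxyl free and the C3 oxygen masked, so 7 is traced to the bis-silyl ether 6 and to alcohol 5. The C3 oxygen carries the bulkier silyl group so that the primary one can be removed beside it. A silyl ether at C7 in the earlier compounds is inert to hypochlorite and is not an allylic leaving group for palladium.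

**C6–H (key disconnection).** Alcohol 5 is traced to vinyl epoxide 4. No skeletal bond is cut: the C6–H bond is removed, the alkene returns to C5=C6, and the C3 oxygen is reconnected to C4. Both stereocentres of 5 then depend on one element, the epoxide. The forward step must ionise C4–O with inversion and put hydrogen on C6, not C4, from the metal face.

**Epoxide.** Epoxide 4 comes from the achiral diene 3. The forward epoxidation must take the cis-disubstituted C3=C4 alkene rather than the tetrasubstituted C5=C6 alkene, and one face of it.

**To the starting material.** Diene 3 is the silyl ether of safranol 2, which is the 1,2-reduction product of safranal 1. Three routine steps reach the key-step precursor.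

## Alternatives that were turned down

**Alternative 1:** The cut is at the central C15=C15' bond. A C20 allylic halide bearing the finished ring and a C10 allylic halide bearing the masked aldehyde would be joined through sulfur and oxidised to the bis-allylic sulfone A1. Base with an in situ halogen source would halogenate next to sulfur, close the episulfone and expel the sulfur bridge to give the protected target A2 (Ramberg–Bäcklund reaction).
- For: it is convergent and late. The aldehyde stays an acetal while base is present, so C6–H is never a vinylogous α-hydrogen. On this point it is stronger than the chosen route, which exposes a free polyenal in step 9.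
- Against: it does not address the ring. C3 and C6 must still be made by some other means and then carried through a hand-built C20 half whose alkenes each need geometric control. The two different allylic partners must be joined unsymmetrically. The halogen source ends as a dihalocarbene in a strongly basic medium, and the electron-rich C4=C5 and polyene alkenes of A1 are exposed to it. The geometry of the new bond is not controlled.
- Comparison: the chosen route buys C8–C8' ready-made in 10 and forms one alkene, so it is much shorter. It accepts base sensitivity in one step and manages it by stoichiometry.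

**Alternative 2:** No skeletal bond is cut; the C3–H bond is formed. The racemic keto ester A3 has C6 α to the ester and γ to the enone carbonyl, so it racemises through its dienolate in mildly basic buffer. A ketoreductase with cofactor recycling would reduce the C3 ketone of one enantiomer from one face to give hydroxy ester A4.
- For: two stereocentres are set in one catalytic step from a cheap racemate with full theoretical conversion. A4 would reach alcohol 7 in two more operations (silylation, ester reduction), against six steps from 1 to 7 here. On step count it is the stronger plan.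
- Against: it needs an enzyme that accepts a hindered conjugated ketone, distinguishes a stereocentre 1,4-remote from the carbonyl, and attacks the correct face. None of these can be argued from structure. The dienolate can also reprotonate at C4 and move the alkene into conjugation with the ester, which drains substrate.
- Comparison: the chosen route enforces the cis relationship by mechanism (anti ionisation, hydrogen from the metal face). Its absolute sense comes from a catalyst available in both hands, and it needs no screening.

**Alternative 3:** The cut is at C6–C7. An enantiopure ring with cis oxygens at C3 and C4 and a C5=C6 alkene would be converted to its C4 stannylmethyl ether A5. Tin–lithium exchange with an alkyllithium gives an α-alkoxy carbanion that shifts [2,3] suprafacially to alcohol A6 (Still–Wittig rearrangement).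
- For: carbon can only arrive at C6, whereas hydride in the chosen key step could also go to C4, so its regiochemistry is more certain. A6 has the C7 hydroxyl free and the C3 oxygen silylated, so steps 5 and 6 of the chosen route would not be needed.
- Against: the precursor already needs two stereocentres (C3 and C4, cis), so the problem is moved to an enantioselective oxygenation plus a diastereoselective reduction. A C–C bond must be made at the congested C6 next to the quaternary C1, whereas safranal 1 supplies C7. A stoichiometric tin reagent is required, and the [1,2] shift competes.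
- Comparison: the chosen route sets both centres from one epoxidation of an achiral diene and forms only a C–H bond at C6. It pays for this with two protecting-group steps and the regiochemical question at the key step.

Key step: step 4

## Route

**Step 1**
Reactants: 1 safranal (2,6,6-trimethylcyclohexa-1,3-diene-1-carbaldehyde)
Product: 2 safranol, (2,6,6-trimethylcyclohexa-1,3-dien-1-yl)methanol
Conditions: NaBH4, MeOH, 0 °C
Reagents that add atoms: none
Why: Borohydride 1,2-reduction of the aldehyde; the carbonyl carbon is far more electrophilic than the hindered diene terminus, so the diene is untouched and no stereocentre is formed.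

**Step 2**
Reactants: 2 safranol
Product: 3 tert-butyl(dimethyl)[(2,6,6-trimethylcyclohexa-1,3-dien-1-yl)methoxy]silane
Conditions: TBSCl, imidazole, DMF, 0 °C to rt
Reagents that add atoms: tert-butyldimethylsilyl chloride, CC(C)(C)[Si](C)(C)Cl
Why: Standard silylation of a primary alcohol under basic conditions, which spare the acid-labile dienylic C7–O bond; the silyl ether survives hypochlorite and is not a leaving group for palladium in step 4.

**Step 3**
Reactants: 3 tert-butyl(dimethyl)[(2,6,6-trimethylcyclohexa-1,3-dien-1-yl)methoxy]silane
Product: 4 (3S,4R)-3,4-epoxide of 3, tert-butyl(dimethyl){[(1R,6S)-2,4,4-trimethyl-7-oxabicyclo[4.1.0]hept-2-en-3-yl]methoxy}silane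
Conditions: (R,R)-[N,N'-bis(3,5-di-tert-butylsalicylidene)cyclohexane-1,2-diaminato]MnCl (5 mol %), 4-phenylpyridine N-oxide (20 mol %), aq NaOCl buffered to pH 11.3 (Na2HPO4), CH2Cl2, 0 °C
Reagents that add atoms: sodium hypochlorite, [Na+].[O-]Cl
Why: Jacobsen–Katsuki epoxidation: the oxo-manganese species formed from the trivalent manganese complex takes cis-disubstituted conjugated alkenes by side-on approach and leaves tetrasubstituted ones, so C3=C4 reacts and C5=C6 stays; the ligand selects the face, and the (R,R) ligand is expected by analogy with 1,2-dihydronaphthalene to give the (3S,4R)-epoxide, whose oxygen lies on the face of the future C3 hydroxyl.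

**Step 4**
Reactants: 4 (3S,4R)-3,4-epoxide of O-silylated safranol
Product: 5 (1S,4R)-4-({[tert-butyl(dimethyl)silyl]oxy}methyl)-3,5,5-trimethylcyclohex-2-en-1-ol (carotenoid 3S,6R; hydroxyl and C7 cis)
Conditions: Pd(OAc)2 (5 mol %), PBu3 (10 mol %), HCO2H (3 equiv), Et3N (3.5 equiv), THF, 0 °C to rt
Reagents that add atoms: none
Why: Zerovalent palladium, formed in the flask from Pd(OAc)2 and PBu3, ionises the strained allylic C4–O bond of 4 from the face opposite the oxygen and gives an η3-allyl complex of divalent palladium over C4–C5–C6, the C3 oxygen being left as an alkoxide that the ammonium formate protonates. Formate bound to palladium loses CO2, and the resulting palladium hydride passes hydrogen to an allyl terminus from the metal face by reductive elimination. The closest known reaction type is the palladium-catalysed formate hydrogenolysis of alkenyl oxiranes and of cyclic allylic formates and carbonates, in which hydride goes to the more substituted allyl terminus, anti to the departed oxygen, even at ring carbons next to a quaternary centre. No ring is closed and no skeletal bond is formed. The one new stereocentre, C6, is controlled by the epoxide: palladium sits anti to the oxygen and hydrogen arrives on the palladium face, so C6–H is trans and C7 cis to the C3 hydroxyl. C3 is not touched and keeps the configuration set in step 3. The selectivity needed is transfer to C6 and not C4; it should follow because C6 is the fully substituted terminus and because, in the σ-allyl form, palladium prefers the less hindered secondary C4, from where the hydrogen is passed to C6 inside the coordination sphere. Et3N in excess over HCO2H keeps the acid-labile vinyl epoxide from opening by a cationic path.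

**Step 5**
Reactants: 5 (1S,4R)-4-({[tert-butyl(dimethyl)silyl]oxy}methyl)-3,5,5-trimethylcyclohex-2-en-1-ol
Product: 6 tert-butyl(dimethyl){[(1R,4S)-2,6,6-trimethyl-4-{[tri(propan-2-yl)silyl]oxy}cyclohex-2-en-1-yl]methoxy}silane
Conditions: TIPSOTf, 2,6-lutidine, CH2Cl2, −78 to 0 °C
Reagents that add atoms: triisopropylsilyl trifluoromethanesulfonate, CC(C)[Si](OS(=O)(=O)C(F)(F)F)(C(C)C)C(C)C
Why: Silylation of the secondary allylic alcohol with a silyl triflate and a hindered base; the bulky triisopropylsilyl group is chosen so that the primary tert-butyldimethylsilyl ether can be removed beside it.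

**Step 6**
Reactants: 6 bis-silyl ether
Product: 7 [(1R,4S)-2,6,6-trimethyl-4-{[tri(propan-2-yl)silyl]oxy}cyclohex-2-en-1-yl]methanol
Conditions: HF·pyridine, pyridine, THF, 0 °C to rt
Reagents that add atoms: none
Why: Buffered fluoride cleaves the less hindered primary tert-butyldimethylsilyl ether much faster than the secondary triisopropylsilyl ether, and the pyridine buffer keeps the allylic C3–O bond from ionising.

**Step 7**
Reactants: 7 [(1R,4S)-2,6,6-trimethyl-4-{[tri(propan-2-yl)silyl]oxy}cyclohex-2-en-1-yl]methanol
Product: 8 1-phenyl-5-({[(1R,4S)-2,6,6-trimethyl-4-{[tri(propan-2-yl)silyl]oxy}cyclohex-2-en-1-yl]methyl}sulfanyl)-1H-tetrazole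
Conditions: 1-phenyl-1H-tetrazole-5-thiol, PPh3, DIAD, THF, 0 °C to rt
Reagents that add atoms: 1-phenyl-1H-tetrazole-5-thiol, Sc1nnnn1-c1ccccc1
Why: Mitsunobu thioetherification: the acidic tetrazole thiol displaces the activated primary C7–O by SN2; C7 is β-branched, so the reaction should be slower than usual but has no competing pathway, and neither stereocentre is involved.

**Step 8**
Reactants: 8 tetrazolyl sulfide
Product: 9 1-phenyl-5-({[(1R,4S)-2,6,6-trimethyl-4-{[tri(propan-2-yl)silyl]oxy}cyclohex-2-en-1-yl]methyl}sulfonyl)-1H-tetrazole
Conditions: (NH4)6Mo7O24·4H2O (10 mol %), 30% aq H2O2, EtOH, 0 °C to rt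
Reagents that add atoms: hydrogen peroxide, OO
Why: Molybdate-catalysed peroxide oxidation takes sulfur to the sulfone far faster than it epoxidises an unactivated trisubstituted alkene, which a peracid would not guarantee; the silyl ether is stable.

**Step 9**
Reactants: 9 tetrazolyl sulfone; 10 crocetin dialdehyde, (2E,4E,6E,8E,10E,12E,14E)-2,6,11,15-tetramethylhexadeca-2,4,6,8,10,12,14-heptaenedial
Product: 12 O3-triisopropylsilyl ether of the target (3S,6R)-3-[tri(propan-2-yl)silyloxy]-8'-apo-ε-caroten-8'-al, via potassium sulfonyl carbanion 11 (not isolated)
Conditions: KN(SiMe3)2 (0.98 equiv), THF, −78 °C; then cannula into 10 (3 equiv), THF, −60 °C to rt, dark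
Reagents that add atoms: none
Why: Julia–Kocienski olefination: the carbanion adds to one aldehyde of 10, the alkoxide moves the tetrazole from sulfur to oxygen (Smiles rearrangement) and anti elimination forms C7=C8; phenyltetrazolyl sulfones with a potassium counter-ion favour the E alkene, which is also the thermodynamically preferred conjugated isomer; excess 10 holds the reaction to one end, and a slight deficit of base consumed before the aldehyde is met keeps the C6–H of the polyenal product away from free base.

**Step 10**
Reactants: 12 O3-triisopropylsilyl ether of the target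
Product: 13 target, (2E,4E,6E,8E,10E,12E,14E,16E)-17-[(1R,4S)-4-hydroxy-2,6,6-trimethylcyclohex-2-en-1-yl]-2,6,11,15-tetramethylheptadeca-2,4,6,8,10,12,14,16-octaenal
Conditions: Bu4NF, AcOH (1:1), THF, 0 °C to rt, dark
Reagents that add atoms: none
Why: Fluoride cleavage of the silyl ether; acetic acid buffers the fluoride so that the vinylogously acidic C6–H and the polyenal are not exposed to base, and no strong acid is present that could ionise the allylic C3–O bond; C3 and C6 are untouched.

## Compound list

1 | safranal, 2,6,6-trimethylcyclohexa-1,3-diene-1-carbaldehyde | CC1=C(C=O)C(C)(C)CC=C1 | starting material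
2 | safranol, (2,6,6-trimethylcyclohexa-1,3-dien-1-yl)methanol | CC1=C(CO)C(C)(C)CC=C1 | intermediate
3 | tert-butyl(dimethyl)[(2,6,6-trimethylcyclohexa-1,3-dien-1-yl)methoxy]silane | CC1=C(CO[Si](C)(C)C(C)(C)C)C(C)(C)CC=C1 | intermediate
4 | tert-butyl(dimethyl){[(1R,6S)-2,4,4-trimethyl-7-oxabicyclo[4.1.0]hept-2-en-3-yl]methoxy}silane (carotenoid 3S,4R epoxide) | CC1=C(CO[Si](C)(C)C(C)(C)C)C(C)(C)C[C@@H]2O[C@H]12 | intermediate
5 | (1S,4R)-4-({[tert-butyl(dimethyl)silyl]oxy}methyl)-3,5,5-trimethylcyclohex-2-en-1-ol | CC1=C[C@@H](O)CC(C)(C)[C@H]1CO[Si](C)(C)C(C)(C)C | intermediate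
6 | tert-butyl(dimethyl){[(1R,4S)-2,6,6-trimethyl-4-{[tri(propan-2-yl)silyl]oxy}cyclohex-2-en-1-yl]methoxy}silane | CC1=C[C@@H](O[Si](C(C)C)(C(C)C)C(C)C)CC(C)(C)[C@H]1CO[Si](C)(C)C(C)(C)C | intermediate
7 | [(1R,4S)-2,6,6-trimethyl-4-{[tri(propan-2-yl)silyl]oxy}cyclohex-2-en-1-yl]methanol | CC1=C[C@@H](O[Si](C(C)C)(C(C)C)C(C)C)CC(C)(C)[C@H]1CO | intermediate
8 | 1-phenyl-5-({[(1R,4S)-2,6,6-trimethyl-4-{[tri(propan-2-yl)silyl]oxy}cyclohex-2-en-1-yl]methyl}sulfanyl)-1H-tetrazole | CC1=C[C@@H](O[Si](C(C)C)(C(C)C)C(C)C)CC(C)(C)[C@H]1CSc1nnnn1-c1ccccc1 | intermediate
9 | 1-phenyl-5-({[(1R,4S)-2,6,6-trimethyl-4-{[tri(propan-2-yl)silyl]oxy}cyclohex-2-en-1-yl]methyl}sulfonyl)-1H-tetrazole | CC1=C[C@@H](O[Si](C(C)C)(C(C)C)C(C)C)CC(C)(C)[C@H]1CS(=O)(=O)c1nnnn1-c1ccccc1 | intermediate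
10 | crocetin dialdehyde, (2E,4E,6E,8E,10E,12E,14E)-2,6,11,15-tetramethylhexadeca-2,4,6,8,10,12,14-heptaenedial | O=C/C(C)=C/C=C/C(C)=C/C=C/C=C(C)/C=C/C=C(\C)C=O | starting material
11 | potassium salt of the C7 carbanion of 9 | [K+].CC1=C[C@@H](O[Si](C(C)C)(C(C)C)C(C)C)CC(C)(C)[C@H]1[CH-]S(=O)(=O)c1nnnn1-c1ccccc1 | intermediate
12 | (3S,6R)-3-{[tri(propan-2-yl)silyl]oxy}-8'-apo-ε-caroten-8'-al | CC1=C[C@@H](O[Si](C(C)C)(C(C)C)C(C)C)CC(C)(C)[C@H]1/C=C/C(C)=C/C=C/C(C)=C/C=C/C=C(C)/C=C/C=C(\C)C=O | intermediate
13 | (3S,6R)-3-hydroxy-8'-apo-ε-caroten-8'-al; (2E,4E,6E,8E,10E,12E,14E,16E)-17-[(1R,4S)-4-hydroxy-2,6,6-trimethylcyclohex-2-en-1-yl]-2,6,11,15-tetramethylheptadeca-2,4,6,8,10,12,14,16-octaenal | CC1=C[C@@H](O)CC(C)(C)[C@H]1/C=C/C(C)=C/C=C/C(C)=C/C=C/C=C(C)/C=C/C=C(\C)C=O | target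

## Step count and least certain steps

Total: 10 steps. Longest linear sequence: 10 steps, from 1 to 13; 10 enters in step 9 as purchased.

**Step 4 (key step).** The most likely failure is hydrogen transfer to C4 instead of C6, because C6 lies beside the quaternary C1 and carries the silyloxymethyl group. That would keep the C5=C6 alkene and create no C6 stereocentre. A second risk is that slow formate transfer lets the allyl complex isomerise the epoxide to an unsaturated ketone or dienol by β-hydride loss. The fallback sets out from 4 and returns at 5, and it replaces metal hydride transfer by a sigmatropic one. Epoxide 4 is opened with hydrazine hydrate in EtOH by SN2 attack at the allylic C4 with inversion. This should give (1S,2S)-4-({[tert-butyl(dimethyl)silyl]oxy}methyl)-2-hydrazinyl-3,5,5-trimethylcyclohex-3-en-1-ol F1, with nitrogen trans to the C3 hydroxyl. Dehydrogenation of F1 with DIAD in CH2Cl2 at 0 °C gives the allylic diazene (1S,2S)-4-({[tert-butyl(dimethyl)silyl]oxy}methyl)-2-diazenyl-3,5,5-trimethylcyclohex-3-en-1-ol F2, which is not isolated. F2 loses nitrogen by a retro-ene shift that can only deliver its hydrogen to C6, on the face of the C4–N bond and therefore anti to the C3 oxygen, to give 5. The open point of this fallback is the site of hydrazine attack (C4 against C3).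

**Step 3.** The most likely failure is incomplete facial selectivity on this diene, whose conjugating group is a substituted alkene, not an arene. Some attack at the tetrasubstituted alkene and loss of the labile vinyl epoxide on isolation are lesser risks; 4 would be used crude. The fallback sets out from 5 and returns at 5, replacing reliance on the catalyst by separation of diastereomers. Enantio-enriched 5 is acylated with (1S)-camphanic chloride, Et3N and catalytic 4-dimethylaminopyridine in CH2Cl2 to (1S,4R)-4-({[tert-butyl(dimethyl)silyl]oxy}methyl)-3,5,5-trimethylcyclohex-2-en-1-yl (1S,4R)-4,7,7-trimethyl-3-oxo-2-oxabicyclo[2.2.1]heptane-1-carboxylate F3. F3 is freed of the diastereomer from the minor enantiomer by crystallisation or chromatography and cleaved with K2CO3 in MeOH back to 5.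

**Step 9.** The likely failures are olefination at both ends of 10, incomplete E selectivity at C7=C8 with a conjugated aldehyde, and base-induced epimerisation at C6 or alkene migration once the polyenal has formed. The fallback sets out from 10 and carbanion 11 and returns at 12, with the far aldehyde masked. Dialdehyde 10 is treated with one equivalent of HC(OMe)3 and catalytic pyridinium p-toluenesulfonate in MeOH/CH2Cl2. The mono-acetal (2E,4E,6E,8E,10E,12E,14E)-16,16-dimethoxy-2,6,11,15-tetramethylhexadeca-2,4,6,8,10,12,14-heptaenal F4 is separated from recyclable 10 and bis-acetal. Carbanion 11 is added to a small excess of F4 to give the C8' dimethyl acetal of 12, F5, in which C6–H is no longer vinylogous to a carbonyl. Pyridinium p-toluenesulfonate in wet acetone then releases 12.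

**Step 10.** The likely failure is slow cleavage of the hindered secondary silyl ether, so that the polyenal sits for long in a fluoride medium and C6 epimerises or the ring alkene migrates. More acidic reagents would risk ionising the allylic C3–O bond. The fallback sets out from 9 and returns at 13, removing the silyl group before the polyene exists. Sulfone 9 is treated with HF·pyridine in THF to give 5-({[(1R,4S)-4-hydroxy-2,6,6-trimethylcyclohex-2-en-1-yl]methyl}sulfonyl)-1-phenyl-1H-tetrazole F6. Two equivalents of KN(SiMe3)2 at −78 °C give the dipotassium alkoxide carbanion F7, which is added to excess 10 and should give 13 directly after a buffered work-up.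

## Further compounds

F1 | step 4 | (1S,2S)-4-({[tert-butyl(dimethyl)silyl]oxy}methyl)-2-hydrazinyl-3,5,5-trimethylcyclohex-3-en-1-ol | CC1=C(CO[Si](C)(C)C(C)(C)C)C(C)(C)C[C@H](O)[C@H]1NN
F2 | step 4 | (1S,2S)-4-({[tert-butyl(dimethyl)silyl]oxy}methyl)-2-diazenyl-3,5,5-trimethylcyclohex-3-en-1-ol | CC1=C(CO[Si](C)(C)C(C)(C)C)C(C)(C)C[C@H](O)[C@H]1N=N
F3 | step 3 | (1S,4R)-4-({[tert-butyl(dimethyl)silyl]oxy}methyl)-3,5,5-trimethylcyclohex-2-en-1-yl (1S,4R)-4,7,7-trimethyl-3-oxo-2-oxabicyclo[2.2.1]heptane-1-carboxylate | CC1=C[C@@H](OC(=O)[C@@]23CC[C@@](C)(C(=O)O2)C3(C)C)CC(C)(C)[C@H]1CO[Si](C)(C)C(C)(C)C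
F4 | step 9 | (2E,4E,6E,8E,10E,12E,14E)-16,16-dimethoxy-2,6,11,15-tetramethylhexadeca-2,4,6,8,10,12,14-heptaenal | O=C/C(C)=C/C=C/C(C)=C/C=C/C=C(C)/C=C/C=C(\C)C(OC)OC
F5 | step 9 | C8' dimethyl acetal of 12, triisopropyl{[(1S,4R)-4-[(1E,3E,5E,7E,9E,11E,13E,15E)-17,17-dimethoxy-3,7,12,16-tetramethylheptadeca-1,3,5,7,9,11,13,15-octaenyl]-3,5,5-trimethylcyclohex-2-en-1-yl]oxy}silane | CC1=C[C@@H](O[Si](C(C)C)(C(C)C)C(C)C)CC(C)(C)[C@H]1/C=C/C(C)=C/C=C/C(C)=C/C=C/C=C(C)/C=C/C=C(\C)C(OC)OC
F6 | step 10 | 5-({[(1R,4S)-4-hydroxy-2,6,6-trimethylcyclohex-2-en-1-yl]methyl}sulfonyl)-1-phenyl-1H-tetrazole | CC1=C[C@@H](O)CC(C)(C)[C@H]1CS(=O)(=O)c1nnnn1-c1ccccc1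
F7 | step 10 | dipotassium salt of F6 (C3 alkoxide, C7 carbanion) | [K+].[K+].CC1=C[C@@H]([O-])CC(C)(C)[C@H]1[CH-]S(=O)(=O)c1nnnn1-c1ccccc1
A1 | alternative 1 | bis-allylic C15/C15' sulfone carrying the O3-silylated ring and the C8' dimethyl acetal | CC1=C[C@@H](O[Si](C)(C)C(C)(C)C)CC(C)(C)[C@H]1/C=C/C(C)=C/C=C/C(C)=C/CS(=O)(=O)C/C=C(C)/C=C/C=C(\C)C(OC)OC
A2 | alternative 1 | target as O3 tert-butyldimethylsilyl ether and C8' dimethyl acetal | CC1=C[C@@H](O[Si](C)(C)C(C)(C)C)CC(C)(C)[C@H]1/C=C/C(C)=C/C=C/C(C)=C/C=C/C=C(C)/C=C/C=C(\C)C(OC)OC
A3 | alternative 2 | ethyl 2,6,6-trimethyl-4-oxocyclohex-2-ene-1-carboxylate (racemic) | CC1=CC(=O)CC(C)(C)C1C(=O)OCC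
A4 | alternative 2 | ethyl (1R,4S)-4-hydroxy-2,6,6-trimethylcyclohex-2-ene-1-carboxylate | CC1=C[C@@H](O)CC(C)(C)[C@H]1C(=O)OCC
A5 | alternative 3 | tributyl({[(1R,6S)-6-{[tert-butyl(dimethyl)silyl]oxy}-2,4,4-trimethylcyclohex-2-en-1-yl]oxy}methyl)stannane | CC1=CC(C)(C)C[C@H](O[Si](C)(C)C(C)(C)C)[C@@H]1OC[Sn](CCCC)(CCCC)CCCC
A6 | alternative 3 | [(1R,4S)-4-{[tert-butyl(dimethyl)silyl]oxy}-2,6,6-trimethylcyclohex-2-en-1-yl]methanol | CC1=C[C@@H](O[Si](C)(C)C(C)(C)C)CC(C)(C)[C@H]1CO
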